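## Analysis of the target

The target 20 is a 3,3''-linked biflavonoid: a naringenin-type flavanone (rings A, C and B, unprimed locants) whose C3 carries C3'' of an apigenin-type flavone (doubly primed locants). Ring C holds the only two stereocentres, C2 (S, bearing the 4-hydroxyphenyl ring B) and C3 (R, bearing the flavonyl group). They are adjacent and trans, with both large groups equatorial, which is the thermodynamically preferred arrangement. C3–H is α to the C4 ketone and enolises easily, and O1–C2 is β to that ketone, so base or a strong Lewis acid can open ring C to a 2'-hydroxychalcone and erase C2; the six free phenols add acid–base and oxidative sensitivity. The hard points are the congested C3–C3'' bond, which lies between two carbons that each sit between an aryl group and a carbonyl group, and the need to set C2 absolutely in a form that survives to the end, whereas C3 can be left to thermodynamics. The strategy rests on C2–C3–C4 of ring C together with the ring A oxygen O1: with C4 at the carbinol level and C2=C3 as an alkene, ionisation at C4 gives an allyl cation conjugated to ring A, that is, a vinyl o-quinone methide, whose O1 can close on C2. The 2H-chromene formed in this way has C2 as its only stereocentre and no carbonyl next to it, so C2 is made under catalyst control and then meets only neutral or weakly acidic conditions. All six phenols are carried as benzyl ethers, so that the last step is a neutral hydrogenolysis and not a Lewis-acid dealkylation of a configurationally fragile flavanone.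

## Retrosynthetic reasoning

Target 20 to hexabenzyl ether 19. The six O–benzyl bonds are cut last. Benzyl is preferred to smaller alkyl groups because it leaves by neutral hydrogenolysis; a Lewis-acid dealkylation at this stage would coordinate the C4 carbonyl of a 3-substituted flavanone and invite opening of O1–C2. The forward step only has to spare the tetrasubstituted flavone double bond and the benzylic C2–O1 bond.

19 to flavan-4-ol 17 (through the cis ketone 18) and on to chromene 15. The C4 carbonyl is taken back to a carbinol, and C3–H and C4–O are removed across C3=C4. The oxidation level is adjusted here because the C3=C4 alkene of 15 has a single CH terminus, C4, so an anti-Markovnikov hydration can place oxygen only at C4. The syn addition should come from the face away from the C2 aryl group and so give the 2,3-cis relationship in 17. This does not matter: C4 is oxidised, and C3, once α to the ketone in 18, equilibrates by enolisation to the trans isomer 19. What is gained is that C2 is the one stereocentre that has to be made selectively.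

15 to allylic alcohol 13 (through the quinone methide 14). The O1–C2 bond is cut. It is cut here and not at C3–C4 or C2–C3 because this is the only ring C bond whose formation creates C2 from a precursor that is achiral at that carbon and needs no carbonyl at C4. 13 ionises at its doubly benzylic carbinol to 14, and O1 closes on C2. The carbinol stereocentre of 13 disappears on ionisation, so 13 can be racemic. The forward reaction has to ionise only that carbinol, keep the cation paired with a chiral counter-anion, and close on one face of C2.

13 to 2'-hydroxychalcone 12 and its MOM ether 11. A carbonyl 1,2-reduction and an acetal cleavage are undone. The phenol that becomes O1 must be free in 13 but masked during the base-mediated carbon–carbon bond formations, where a free 2'-phenol would add to the enone and give a racemic flavanone. The acetal is removed before the reduction because 13 would not survive the acid.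

11 to ketone 9 and aldehyde 10. The C2=C3 double bond is cut as an aldol condensation. This fixes the connectivity without ambiguity, flavonyl on the α-carbon and aryl on the β-carbon. It should also give the E alkene, with the β-aryl group trans to the aroyl group, which is the geometry that places this aryl group on the outside of the closing hexatriene in 14. Routes that add an acyl group across a carbon–carbon triple bond were set aside, because nothing in the structure fixes which alkyne carbon would be acylated and sterics point to the wrong one.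

9 to iodoflavone 7 and acetophenone 8. The C3''–CH2 bond is cut as a ketone α-arylation. It is the most hindered bond of the skeleton, and it is formed where the regiochemistry is defined by the carbon–iodine bond of 7 and where both partners derive from the same acetophenone 1.

7 to flavone 5, diketone 4 and the starting materials 1 and 2; 8 to 1. The flavone is opened at O1''–C2'' to 4, and 4 at its central carbon to 1 and 2. Iodine is placed at C3'' of 5 through the lithio compound 6; an electrophilic iodination would go to C6''/C8'' of the dialkoxylated ring instead. 8 is 1 with its chelated phenol masked as the MOM ether.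

## Alternatives that were turned down

Alternative 1: The disconnection is C3–C4 of ring C, with the flavone still open as a 1,3-diketone. In the forward step a chiral carbene catalyst turns the aldehyde of the racemic aryl ether A2 into an acyl-anion equivalent, which adds 6-exo-trig to the alkylidene 1,3-diketone and gives flavanone A1. The ether carbon of A2 would have to epimerise under the conditions so that one enantiomer is drained (dynamic kinetic resolution). In its favour, the step reaches the ketone oxidation level directly and forms C3–C4 and both stereocentres at once. The endgame is a single acid treatment that removes the acetal groups and cyclodehydrates the diketone to the flavone, so after the key step it is clearly shorter than the chosen route (one step against three). Against it, A2 is a γ-aryloxy alkylidene diketone that can lose phenoxide or isomerise to an enol ether under base. The attacked carbon sits next to two aroyl groups, one of them 2,6-disubstituted. A dynamic resolution must work on top of an enantioselective C–C bond formation. Finally A1 is a flavanone with an acidic C3–H in a basic medium, where ring opening and reclosure can scramble C2 and C3 after they are set. The chosen strategy gives up the short endgame. In return it controls one stereocentre in a unimolecular C–O closure and never exposes a flavanone to base.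

Alternative 2: The disconnection cuts O1–C2 and C3–C4 together, as a [4+2] cycloaddition. In the forward step a confined chiral Brønsted acid ionises the acetal A5 to an oxygen-substituted o-quinone methide, which adds as a heterodiene across the styryl double bond of A4 and gives the 4-methoxyflavan A3. This is the most convergent plan: A4 is one Heck coupling away from an iodoflavone such as 7, two bonds and ring C form in one step, and the trans C2/C3 relationship follows stereospecifically from the E alkene. On convergence, and on setting C3 directly and not by equilibration, it is stronger than the chosen strategy. Against it, the step is bimolecular. The heterodiene is stabilised by two alkoxy donors and flanked by an ortho substituent, and the alkene carbon that must attack it carries the bulky flavonyl group. Face, endo/exo and enantiocontrol must all hold without a tether. The C4 methoxy group then has to be hydrolysed and oxidised, and six methyl ethers have to be removed with a strong Lewis acid from an epimerisable flavanone. The chosen strategy has a longer linear sequence to its precursor, but its key step is intramolecular and has one stereocentre to control.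

Alternative 3: The disconnection cuts O1–C8a and C4–C4a, so ring A is delivered as an aryne. In the forward step the alkoxide of the β-hydroxy ester A7 adds to the aryne released from A8 by a fluoride source, at the aryne carbon remote from the methoxy group. The aryl anion formed next to that methoxy group then attacks the ester and closes ring C to give A6. In its favour, both stereocentres come from an established asymmetric aldol reaction, so no new asymmetric step is needed and on this point it is stronger than the chosen strategy. The regiochemistry of the aryne addition matches the 5,7-oxygenation, the ketone level is reached directly, and only deprotection remains. Against it, the alkoxide of a β-hydroxy ester with an aryl-flanked, acidic α-hydrogen is set up for retro-aldol cleavage and α-epimerisation. The aryl anion can be quenched by that same C–H and give O-arylation only. A6 is formed in a basic fluoride medium, where O1–C2 can open. The last step must still strip six methyl ethers with a strong Lewis acid. The chosen strategy has to create C2 by asymmetric catalysis, but it keeps every intermediate that carries C2 away from base and ends with a neutral deprotection.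

Key step: step 9

Remark on the chemistry: in step 9 whichever antipode of the acid delivers the (2R)-chromene is used.

Step 1
Reactants: 1 1-[2,4-bis(benzyloxy)-6-hydroxyphenyl]ethan-1-one; 2 4-(benzyloxy)benzoyl chloride
Product: 4 1-[2,4-bis(benzyloxy)-6-hydroxyphenyl]-3-[4-(benzyloxy)phenyl]propane-1,3-dione, via dilithium enolate 3 (not isolated)
Conditions: LiN(SiMe3)2 (3.2 equiv), THF, −78 → −10 °C; then 2, −78 °C → rt; HCl (aq)
Reagents that add atoms: none
Why: Claisen-type C-aroylation of the dilithium phenoxide–enolate 3 (one-pot variant of the Baker–Venkataraman route); the third equivalent of base deprotonates the 1,3-diketone as it forms and stops further acylation.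

Step 2
Reactants: 4 1-[2,4-bis(benzyloxy)-6-hydroxyphenyl]-3-[4-(benzyloxy)phenyl]propane-1,3-dione
Product: 5 5,7-bis(benzyloxy)-2-[4-(benzyloxy)phenyl]-4H-chromen-4-one
Conditions: NaOAc, AcOH, 100 °C
Reagents that add atoms: none
Why: Acid-catalysed cyclodehydration: the phenol adds to the aroyl carbonyl (6-exo-trig) and water is lost to give the chromen-4-one; buffered acetic acid should spare the benzyl ethers.

Step 3
Reactants: 5 5,7-bis(benzyloxy)-2-[4-(benzyloxy)phenyl]-4H-chromen-4-one
Product: 7 5,7-bis(benzyloxy)-2-[4-(benzyloxy)phenyl]-3-iodo-4H-chromen-4-one, via 3-lithioflavone 6 (not isolated)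
Conditions: LiN(iPr)2 (1.3 equiv), THF, −78 °C; I2, −78 → −20 °C
Reagents that add atoms: iodine, II
Why: Directed deprotonation of the only vinylic, carbonyl-flanked C–H (C3) by the amide base at low temperature, then iodinolysis of the C–Li bond; an electrophilic iodination would instead attack C6/C8 of the dialkoxylated ring.

Step 4
Reactants: 1 1-[2,4-bis(benzyloxy)-6-hydroxyphenyl]ethan-1-one
Product: 8 1-[2,4-bis(benzyloxy)-6-(methoxymethoxy)phenyl]ethan-1-one
Conditions: MOMCl, Cs2CO3, DMF, 0 °C → rt
Reagents that add atoms: chloromethyl methyl ether, COCCl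
Why: Williamson-type O-alkylation of the chelated phenoxide; the acetal survives the basic steps 5 and 6 and keeps the phenol from adding to the enone made in step 6.

Step 5
Reactants: 7 5,7-bis(benzyloxy)-2-[4-(benzyloxy)phenyl]-3-iodo-4H-chromen-4-one; 8 1-[2,4-bis(benzyloxy)-6-(methoxymethoxy)phenyl]ethan-1-one
Product: 9 3-{2-[2,4-bis(benzyloxy)-6-(methoxymethoxy)phenyl]-2-oxoethyl}-5,7-bis(benzyloxy)-2-[4-(benzyloxy)phenyl]-4H-chromen-4-one
Conditions: tris(dibenzylideneacetone)dipalladium Pd2(dba)3 (2.5 mol%), 2-dicyclohexylphosphino-2',4',6'-triisopropylbiphenyl (6 mol%), K3PO4, toluene, 90 °C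
Reagents that add atoms: none
Why: Palladium-catalysed ketone α-arylation: zerovalent palladium inserts into the C3–I bond, the potassium enolate of 8 takes the place of iodide, and reductive elimination forms C3''–CH2. The bulky biaryl phosphine drives reductive elimination at the doubly ortho-substituted carbon, the mild phosphate base spares the flavone, and the site of coupling is fixed by the iodine.

Step 6
Reactants: 9 3-{2-[2,4-bis(benzyloxy)-6-(methoxymethoxy)phenyl]-2-oxoethyl}-5,7-bis(benzyloxy)-2-[4-(benzyloxy)phenyl]-4H-chromen-4-one; 10 4-(benzyloxy)benzaldehyde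
Product: 11 3-{(1E)-3-[2,4-bis(benzyloxy)-6-(methoxymethoxy)phenyl]-1-[4-(benzyloxy)phenyl]-3-oxoprop-1-en-2-yl}-5,7-bis(benzyloxy)-2-[4-(benzyloxy)phenyl]-4H-chromen-4-one (aroyl group trans to the β-aryl group)
Conditions: piperidine (0.3 equiv), AcOH (0.3 equiv), toluene, reflux (Dean–Stark)
Reagents that add atoms: none
Why: Knoevenagel-type aldol condensation of the methylene of 9, activated by the ketone and the flavonyl group, with aldehyde 10. Elimination under equilibrating conditions should give the E isomer, as for α-aryl chalcones, and the connectivity (flavonyl on the α-carbon, aryl on the β-carbon) cannot be otherwise.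

Step 7
Reactants: 11 the MOM-protected (E)-chalcone of step 6
Product: 12 3-{(1E)-3-[2,4-bis(benzyloxy)-6-hydroxyphenyl]-1-[4-(benzyloxy)phenyl]-3-oxoprop-1-en-2-yl}-5,7-bis(benzyloxy)-2-[4-(benzyloxy)phenyl]-4H-chromen-4-one
Conditions: HCl (1 M), MeOH/THF, 40 °C
Reagents that add atoms: none
Why: Acetal hydrolysis: the MOM ether ortho to the ketone is cleaved by dilute acid through its oxocarbenium ion, while the benzyl ethers and the flavone should survive. The 6'-alkoxylated, α-substituted 2'-hydroxychalcone should not close to the flavanone at a useful rate under these conditions.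

Step 8
Reactants: 12 the 2'-hydroxychalcone of step 7
Product: 13 3-{(1E)-3-[2,4-bis(benzyloxy)-6-hydroxyphenyl]-1-[4-(benzyloxy)phenyl]-3-hydroxyprop-1-en-2-yl}-5,7-bis(benzyloxy)-2-[4-(benzyloxy)phenyl]-4H-chromen-4-one, racemic at the carbinol carbon
Conditions: NaBH4, CeCl3·7H2O, MeOH/THF, −20 → 0 °C; NaHCO3 (aq) work-up, no silica
Reagents that add atoms: none
Why: Luche reduction: cerium-activated 1,2-hydride addition to the enone carbonyl, while the flavone carbonyl, a vinylogous ester, should not be reduced. The new carbinol is racemic, which is immaterial, and the basic work-up keeps the very ionisable alcohol from closing before it meets the catalyst.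

Step 9
Reactants: 13 the racemic (E)-allylic alcohol of step 8
Product: 15 5,7-bis(benzyloxy)-3-{(2R)-5,7-bis(benzyloxy)-2-[4-(benzyloxy)phenyl]-2H-chromen-3-yl}-2-[4-(benzyloxy)phenyl]-4H-chromen-4-one, via vinyl o-quinone methide 14 (not isolated)
Conditions: 3,3'-bis(2,4,6-triisopropylphenyl)-1,1'-binaphthalene-2,2'-diyl N-(trifluoromethylsulfonyl)phosphoramide (5 mol%; the enantiomer that leads to the (2R)-chromene), toluene/CH2Cl2 (4:1), −60 °C; Et3N quench
Reagents that add atoms: none
Why: The acid protonates the doubly benzylic, allylic C4 hydroxyl, which leaves as water with help from the ortho-phenol and the two benzyloxy groups; this gives the vinyl o-quinone methide 14, present as a hydrogen-bonded contact ion pair of its O-protonated (hydroxyallyl cation) form with the chiral phosphoramide anion. Ring C then closes by a thermal oxa-6π electrocyclisation across O1=C8a–C4a=C4–C3=C2, equivalent to a 6-endo-trig attack of the phenol oxygen on the allyl terminus C2, and forms O1–C2. The closest known reaction type is the chiral N-triflyl phosphoramide-catalysed dehydrative cyclisation of o-hydroxyphenyl allylic alcohols to 2H-chromenes through chiral contact ion pairs, together with the classical acid-induced conversion of reduced 2'-hydroxychalcones into flav-3-enes. C2 is the only new stereocentre, and because ionisation removes the carbinol stereocentre its configuration is set by the catalyst alone: the anion, anchored to the phenolic O–H, shields one face of the planar cation and fixes the sense of rotation at C2. The step needs enantioface selectivity at C2 (catalyst) and site selectivity for O1, which is the only nucleophile that can reach C2 through a six-membered transition state; attack by the flavone carbonyl oxygen would give a strained oxocarbenium ion that cannot lose a proton and should revert. It also needs a fast closure, which the E alkene secures by placing the 4-(benzyloxy)phenyl group outside and hydrogen inside at the rotating terminus. Low temperature and the base quench are meant to keep the uncatalysed closure of 13 and acid-induced re-ionisation of the C2–O1 bond of 15 negligible.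

Step 10
Reactants: 15 the (2R)-chromene of step 9
Product: 17 5,7-bis(benzyloxy)-3-{(2S,3R,4R)-5,7-bis(benzyloxy)-2-[4-(benzyloxy)phenyl]-4-hydroxy-3,4-dihydro-2H-chromen-3-yl}-2-[4-(benzyloxy)phenyl]-4H-chromen-4-one (2,3-cis, 3,4-trans), via C4 alkylborane 16 (not isolated)
Conditions: BH3·SMe2, THF, 0 °C → rt; then NaOH (aq), H2O2, 0 °C
Reagents that add atoms: hydrogen peroxide, OO
Why: Hydroboration–oxidation: boron adds to C4, the only CH terminus of the trisubstituted alkene (as with isoflav-3-enes), and hydrogen to C3, syn and on the face opposite the pseudo-axial C2 aryl group; oxidation with retention gives the alcohol. The C3 and C4 configurations are corrected or removed in step 11, and C2 is not touched.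

Step 11
Reactants: 17 the flavan-4-ol of step 10
Product: 19 (2S,3R)-5,7-bis(benzyloxy)-3-{5,7-bis(benzyloxy)-2-[4-(benzyloxy)phenyl]-4-oxo-4H-chromen-3-yl}-2-[4-(benzyloxy)phenyl]-2,3-dihydro-4H-chromen-4-one (2,3-trans), via cis-flavanone 18 (not isolated)
Conditions: Dess–Martin periodinane, CH2Cl2, 0 °C → rt; then AcOH, CH2Cl2, rt
Reagents that add atoms: none
Why: Dess–Martin oxidation of the benzylic alcohol gives the 2,3-cis ketone 18. Acid-catalysed enolisation (acetic acid released by the oxidant, topped up) then equilibrates C3 to the diequatorial 2,3-trans isomer without forming the enolate that would open ring C, so C2 should stay intact.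

Step 12
Reactants: 19 the hexabenzyl ether of step 11
Product: 20 (2S,3R)-5,7-dihydroxy-3-[5,7-dihydroxy-2-(4-hydroxyphenyl)-4-oxo-4H-chromen-3-yl]-2-(4-hydroxyphenyl)-2,3-dihydro-4H-chromen-4-one
Conditions: H2 (1 atm), 10% Pd/C, THF/MeOH, rt
Reagents that add atoms: none
Why: Hydrogenolysis of six aryl benzyl ethers under neutral conditions; the tetrasubstituted flavone double bond and the aryl ketone should not be reduced, and no acid or base is present to enolise C3 or open ring C.

Compound list

1 | 1-[2,4-bis(benzyloxy)-6-hydroxyphenyl]ethan-1-one | CC(=O)c1c(O)cc(OCc2ccccc2)cc1OCc1ccccc1 | starting material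
2 | 4-(benzyloxy)benzoyl chloride | O=C(Cl)c1ccc(OCc2ccccc2)cc1 | starting material
3 | dilithium phenoxide–enolate of 1 (not isolated) | [Li]OC(=C)c1c(O[Li])cc(OCc2ccccc2)cc1OCc1ccccc1 | intermediate
4 | 1-[2,4-bis(benzyloxy)-6-hydroxyphenyl]-3-[4-(benzyloxy)phenyl]propane-1,3-dione | O=C(CC(=O)c1ccc(OCc2ccccc2)cc1)c1c(O)cc(OCc2ccccc2)cc1OCc1ccccc1 | intermediate
5 | 5,7-bis(benzyloxy)-2-[4-(benzyloxy)phenyl]-4H-chromen-4-one | O=c1cc(-c2ccc(OCc3ccccc3)cc2)oc2cc(OCc3ccccc3)cc(OCc3ccccc3)c12 | intermediate
6 | 5,7-bis(benzyloxy)-2-[4-(benzyloxy)phenyl]-3-lithio-4H-chromen-4-one (not isolated) | [Li]c1c(-c2ccc(OCc3ccccc3)cc2)oc2cc(OCc3ccccc3)cc(OCc3ccccc3)c2c1=O | intermediate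
7 | 5,7-bis(benzyloxy)-2-[4-(benzyloxy)phenyl]-3-iodo-4H-chromen-4-one | Ic1c(-c2ccc(OCc3ccccc3)cc2)oc2cc(OCc3ccccc3)cc(OCc3ccccc3)c2c1=O | intermediate
8 | 1-[2,4-bis(benzyloxy)-6-(methoxymethoxy)phenyl]ethan-1-one | CC(=O)c1c(OCOC)cc(OCc2ccccc2)cc1OCc1ccccc1 | intermediate
9 | 3-{2-[2,4-bis(benzyloxy)-6-(methoxymethoxy)phenyl]-2-oxoethyl}-5,7-bis(benzyloxy)-2-[4-(benzyloxy)phenyl]-4H-chromen-4-one | O=C(Cc1c(-c2ccc(OCc3ccccc3)cc2)oc2cc(OCc3ccccc3)cc(OCc3ccccc3)c2c1=O)c1c(OCOC)cc(OCc2ccccc2)cc1OCc1ccccc1 | intermediate
10 | 4-(benzyloxy)benzaldehyde | O=Cc1ccc(OCc2ccccc2)cc1 | starting material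
11 | 3-{(1E)-3-[2,4-bis(benzyloxy)-6-(methoxymethoxy)phenyl]-1-[4-(benzyloxy)phenyl]-3-oxoprop-1-en-2-yl}-5,7-bis(benzyloxy)-2-[4-(benzyloxy)phenyl]-4H-chromen-4-one | O=C(c1c(OCOC)cc(OCc2ccccc2)cc1OCc1ccccc1)/C(=C/c1ccc(OCc2ccccc2)cc1)c1c(-c2ccc(OCc3ccccc3)cc2)oc2cc(OCc3ccccc3)cc(OCc3ccccc3)c2c1=O | intermediate
12 | 3-{(1E)-3-[2,4-bis(benzyloxy)-6-hydroxyphenyl]-1-[4-(benzyloxy)phenyl]-3-oxoprop-1-en-2-yl}-5,7-bis(benzyloxy)-2-[4-(benzyloxy)phenyl]-4H-chromen-4-one | O=C(c1c(O)cc(OCc2ccccc2)cc1OCc1ccccc1)/C(=C/c1ccc(OCc2ccccc2)cc1)c1c(-c2ccc(OCc3ccccc3)cc2)oc2cc(OCc3ccccc3)cc(OCc3ccccc3)c2c1=O | intermediate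
13 | 3-{(1E)-3-[2,4-bis(benzyloxy)-6-hydroxyphenyl]-1-[4-(benzyloxy)phenyl]-3-hydroxyprop-1-en-2-yl}-5,7-bis(benzyloxy)-2-[4-(benzyloxy)phenyl]-4H-chromen-4-one, racemic at the carbinol carbon | OC(c1c(O)cc(OCc2ccccc2)cc1OCc1ccccc1)/C(=C/c1ccc(OCc2ccccc2)cc1)c1c(-c2ccc(OCc3ccccc3)cc2)oc2cc(OCc3ccccc3)cc(OCc3ccccc3)c2c1=O | intermediate
14 | vinyl o-quinone methide from 13: 3,5-bis(benzyloxy)-6-ylidene-cyclohexa-2,4-dien-1-one whose exocyclic carbon carries the 2-flavonyl-2-[4-(benzyloxy)phenyl]ethenyl group, flavonyl-bearing carbon on the carbonyl side (not isolated) | O=C1C=C(OCc2ccccc2)C=C(OCc2ccccc2)/C1=C/C(=C/c1ccc(OCc2ccccc2)cc1)c1c(-c2ccc(OCc3ccccc3)cc2)oc2cc(OCc3ccccc3)cc(OCc3ccccc3)c2c1=O | intermediate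
15 | 5,7-bis(benzyloxy)-3-{(2R)-5,7-bis(benzyloxy)-2-[4-(benzyloxy)phenyl]-2H-chromen-3-yl}-2-[4-(benzyloxy)phenyl]-4H-chromen-4-one | C1=C(c2c(-c3ccc(OCc4ccccc4)cc3)oc3cc(OCc4ccccc4)cc(OCc4ccccc4)c3c2=O)[C@@H](c2ccc(OCc3ccccc3)cc2)Oc2cc(OCc3ccccc3)cc(OCc3ccccc3)c12 | intermediate
16 | C4 alkylborane from 15, boron trans to the C3 flavonyl group and to the C2 aryl group (not isolated) | B[C@H]1c2c(OCc3ccccc3)cc(OCc3ccccc3)cc2O[C@H](c2ccc(OCc3ccccc3)cc2)[C@@H]1c1c(-c2ccc(OCc3ccccc3)cc2)oc2cc(OCc3ccccc3)cc(OCc3ccccc3)c2c1=O | intermediate
17 | 5,7-bis(benzyloxy)-3-{(2S,3R,4R)-5,7-bis(benzyloxy)-2-[4-(benzyloxy)phenyl]-4-hydroxy-3,4-dihydro-2H-chromen-3-yl}-2-[4-(benzyloxy)phenyl]-4H-chromen-4-one | O[C@H]1c2c(OCc3ccccc3)cc(OCc3ccccc3)cc2O[C@H](c2ccc(OCc3ccccc3)cc2)[C@@H]1c1c(-c2ccc(OCc3ccccc3)cc2)oc2cc(OCc3ccccc3)cc(OCc3ccccc3)c2c1=O | intermediate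
18 | (2S,3S)-5,7-bis(benzyloxy)-3-{5,7-bis(benzyloxy)-2-[4-(benzyloxy)phenyl]-4-oxo-4H-chromen-3-yl}-2-[4-(benzyloxy)phenyl]-2,3-dihydro-4H-chromen-4-one, 2,3-cis (not isolated) | O=C1c2c(OCc3ccccc3)cc(OCc3ccccc3)cc2O[C@H](c2ccc(OCc3ccccc3)cc2)[C@@H]1c1c(-c2ccc(OCc3ccccc3)cc2)oc2cc(OCc3ccccc3)cc(OCc3ccccc3)c2c1=O | intermediate
19 | (2S,3R)-5,7-bis(benzyloxy)-3-{5,7-bis(benzyloxy)-2-[4-(benzyloxy)phenyl]-4-oxo-4H-chromen-3-yl}-2-[4-(benzyloxy)phenyl]-2,3-dihydro-4H-chromen-4-one, 2,3-trans | O=C1c2c(OCc3ccccc3)cc(OCc3ccccc3)cc2O[C@H](c2ccc(OCc3ccccc3)cc2)[C@H]1c1c(-c2ccc(OCc3ccccc3)cc2)oc2cc(OCc3ccccc3)cc(OCc3ccccc3)c2c1=O | intermediate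
20 | (2S,3R)-5,7-dihydroxy-3-[5,7-dihydroxy-2-(4-hydroxyphenyl)-4-oxo-4H-chromen-3-yl]-2-(4-hydroxyphenyl)-2,3-dihydro-4H-chromen-4-one | O=C1c2c(O)cc(O)cc2O[C@H](c2ccc(O)cc2)[C@H]1c1c(-c2ccc(O)cc2)oc2cc(O)cc(O)c2c1=O | target

Total step count: 12. Longest linear sequence: 11 steps (1 → 4 → 5 → 7 → 9 → 11 → 12 → 13 → 15 → 17 → 19 → 20; step 4 is the side branch).

Steps least certain to work

Step 9 (key step). The most likely failure is low enantiomeric purity. It can arise from closure of 13 before it meets the catalyst (13 ionises very easily), from a loosely held ion pair around the bulky 3-flavonyl cation, or from acid-induced re-ionisation of the C2–O1 bond of 15, whose cation is stabilised by the 4-(benzyloxy)phenyl group. Reversible capture of the cation by the flavone carbonyl oxygen may also slow the closure. The fallback gives up asymmetric induction and resolves. It sets out from 13, which is closed with a catalytic achiral acid (pyridinium p-toluenesulfonate, CH2Cl2, 0 °C), the classical flav-3-ene formation, to the racemic chromene F1. The enantiomers of F1 are separated by preparative chromatography on a chiral stationary phase, and the (2R) enantiomer is 15, where the route is rejoined.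

Step 5. The most likely failure is a stalled coupling: reductive elimination at C3 of the flavone is slow because that carbon lies between the C2 aryl group and the C4 carbonyl, so reduction of the C–I bond or attack of the enolate on the flavone could take over. The fallback forms the same C3''–CH2 bond by alkylation before the flavone exists. It sets out from 8 and 4 and returns at 9. 8 is converted into its trimethylsilyl enol ether F2 (LiN(SiMe3)2, Me3SiCl, THF, −78 °C), and F2 is brominated with N-bromosuccinimide to the α-bromo ketone F3. C-alkylation of the diketone 4 with F3 (K2CO3, acetone) gives the triketone F4. Mild cyclodehydration of the 2-hydroxyaryl 1,3-diketone part of F4 (pyridinium p-toluenesulfonate, MgSO4, toluene, 40 °C) then closes the flavone ring and gives 9. Here the point to watch is Paal–Knorr furan formation from the 1,4-dicarbonyl unit.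

Step 10. The most likely failure is loss of chemoselectivity: the alkene is trisubstituted and flanked by two large groups, so the excess borane and time it needs may lead to reduction of the flavone carbonyl. The fallback reaches the C4 ketone by oxidation–reduction and not by hydroboration. It sets out from 15 and returns at 19. Epoxidation with dimethyldioxirane (acetone, −20 °C), anti to the C2 aryl group, gives the epoxide F5. Its ring A-stabilised C4–O bond opens in aqueous acetone to the 3,4-diol F6 (both C4 epimers are usable). Dess–Martin oxidation of the secondary C4 hydroxyl gives the 3-hydroxy ketone F7. SmI2 (THF/MeOH, −78 °C) then cleaves the C3–O bond α to the ketone, and protonation with acetic acid equilibration as in step 11 gives 19.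

Step 12. The most likely failure is over-reduction, by hydrogenolysis of the benzylic C2–O1 bond with opening of ring C, or incomplete cleavage because partly debenzylated intermediates precipitate. The fallback replaces reductive by acidolytic debenzylation: 19 is treated with BCl3 and pentamethylbenzene as benzyl-cation scavenger (CH2Cl2, −78 °C), a standard non-reductive cleavage of aryl benzyl ethers at a temperature where ring C should not open, and gives 20 directly (no new compound).

## Further compounds

F1 | step 9 | racemic 5,7-bis(benzyloxy)-3-{5,7-bis(benzyloxy)-2-[4-(benzyloxy)phenyl]-2H-chromen-3-yl}-2-[4-(benzyloxy)phenyl]-4H-chromen-4-one | C1=C(c2c(-c3ccc(OCc4ccccc4)cc3)oc3cc(OCc4ccccc4)cc(OCc4ccccc4)c3c2=O)C(c2ccc(OCc3ccccc3)cc2)Oc2cc(OCc3ccccc3)cc(OCc3ccccc3)c12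
F2 | step 5 | ({1-[2,4-bis(benzyloxy)-6-(methoxymethoxy)phenyl]ethenyl}oxy)trimethylsilane | C=C(O[Si](C)(C)C)c1c(OCOC)cc(OCc2ccccc2)cc1OCc1ccccc1
F3 | step 5 | 1-[2,4-bis(benzyloxy)-6-(methoxymethoxy)phenyl]-2-bromoethan-1-one | O=C(CBr)c1c(OCOC)cc(OCc2ccccc2)cc1OCc1ccccc1
F4 | step 5 | 2-[4-(benzyloxy)benzoyl]-1-[2,4-bis(benzyloxy)-6-hydroxyphenyl]-4-[2,4-bis(benzyloxy)-6-(methoxymethoxy)phenyl]butane-1,4-dione | O=C(CC(C(=O)c1ccc(OCc2ccccc2)cc1)C(=O)c1c(O)cc(OCc2ccccc2)cc1OCc1ccccc1)c1c(OCOC)cc(OCc2ccccc2)cc1OCc1ccccc1
F5 | step 10 | 3,4-epoxide of 15, epoxide oxygen trans to the C2 aryl group | O1[C@H]2c3c(OCc4ccccc4)cc(OCc4ccccc4)cc3O[C@H](c3ccc(OCc4ccccc4)cc3)[C@@]12c1c(-c2ccc(OCc3ccccc3)cc2)oc2cc(OCc3ccccc3)cc(OCc3ccccc3)c2c1=O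
F6 | step 10 | 3,4-diol from F5, 3-hydroxyl trans to the C2 aryl group, C4 as a mixture of epimers | OC1c2c(OCc3ccccc3)cc(OCc3ccccc3)cc2O[C@H](c2ccc(OCc3ccccc3)cc2)[C@]1(O)c1c(-c2ccc(OCc3ccccc3)cc2)oc2cc(OCc3ccccc3)cc(OCc3ccccc3)c2c1=O
F7 | step 10 | 3-hydroxy derivative of the flavanone 18/19, 3-hydroxyl trans to the C2 aryl group | O=C1c2c(OCc3ccccc3)cc(OCc3ccccc3)cc2O[C@H](c2ccc(OCc3ccccc3)cc2)[C@]1(O)c1c(-c2ccc(OCc3ccccc3)cc2)oc2cc(OCc3ccccc3)cc(OCc3ccccc3)c2c1=O
F0 | step 12 | none | none
A1 | alternative 1 | (2S,3R)-5,7-bis(methoxymethoxy)-2-[4-(methoxymethoxy)phenyl]-3-{1-[4-(methoxymethoxy)phenyl]-1,3-dioxo-3-[2,4,6-tris(methoxymethoxy)phenyl]propan-2-yl}-2,3-dihydro-4H-chromen-4-one (diketone carbon stereolabile) | O=C1c2c(OCOC)cc(OCOC)cc2O[C@H](c2ccc(OCOC)cc2)[C@H]1C(C(=O)c1ccc(OCOC)cc1)C(=O)c1c(OCOC)cc(OCOC)cc1OCOC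
A2 | alternative 1 | racemic 2-({3-[4-(methoxymethoxy)benzoyl]-1-[4-(methoxymethoxy)phenyl]-4-oxo-4-[2,4,6-tris(methoxymethoxy)phenyl]but-2-en-1-yl}oxy)-4,6-bis(methoxymethoxy)benzaldehyde | O=Cc1c(OCOC)cc(OCOC)cc1OC(c1ccc(OCOC)cc1)C=C(C(=O)c1ccc(OCOC)cc1)C(=O)c1c(OCOC)cc(OCOC)cc1OCOC
A3 | alternative 2 | 2,3-trans-4-methoxyflavan carrying the flavone at C3, hexamethyl ether, C2 and C3 as in the target, 4-methoxy cis to the C2 aryl group | CO[C@@H]1c2c(OC)cc(OC)cc2O[C@H](c2ccc(OC)cc2)[C@H]1c1c(-c2ccc(OC)cc2)oc2cc(OC)cc(OC)c2c1=O
A4 | alternative 2 | 5,7-dimethoxy-2-(4-methoxyphenyl)-3-[(E)-2-(4-methoxyphenyl)ethenyl]-4H-chromen-4-one | COc1ccc(/C=C/c2c(-c3ccc(OC)cc3)oc3cc(OC)cc(OC)c3c2=O)cc1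
A5 | alternative 2 | 2-(dimethoxymethyl)-3,5-dimethoxyphenol | COC(OC)c1c(O)cc(OC)cc1OC
A6 | alternative 3 | (2S,3R)-5,7-dimethoxy-3-[5,7-dimethoxy-2-(4-methoxyphenyl)-4-oxo-4H-chromen-3-yl]-2-(4-methoxyphenyl)-2,3-dihydro-4H-chromen-4-one (hexamethyl ether of 20) | O=C1c2c(OC)cc(OC)cc2O[C@H](c2ccc(OC)cc2)[C@H]1c1c(-c2ccc(OC)cc2)oc2cc(OC)cc(OC)c2c1=O
A7 | alternative 3 | methyl 2-[5,7-dimethoxy-2-(4-methoxyphenyl)-4-oxo-4H-chromen-3-yl]-3-hydroxy-3-(4-methoxyphenyl)propanoate, both centres configured as C3 and C2 of the target | O[C@H](c1ccc(OC)cc1)[C@H](C(=O)OC)c1c(-c2ccc(OC)cc2)oc2cc(OC)cc(OC)c2c1=O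
A8 | alternative 3 | 3,5-dimethoxy-2-(trimethylsilyl)phenyl trifluoromethanesulfonate | FC(F)(F)S(=O)(=O)Oc1cc(OC)cc(OC)c1[Si](C)(C)C
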